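**Plan**
1. Retrosynthesis cuts, in this order: (a) the C4'(sp2)–C5'(sp3) bond of the side chain, between the trisubstituted alkene and the epoxycyclohexyl‑ethyl arm (B‑alkyl Suzuki coupling); (b) the C3–Cα bond of the dioxane head (chiral enolate plus peroxycarbenium ion); (c) O1–C6 and O2–C3 of the 1,2‑dioxane, which gives back O2 and the C3–C6 bond of a cyclobutanol.
2. The enabling feature is the run of four ring carbons C3–C4–C5–C6 bridged by O1–O2, with C6 fully substituted. A cyclobutanol with its carbinol at C3 and its quaternary carbon at C6 opens by strain‑driven β‑scission to a tertiary C6 radical, takes up O2 and recloses on the C3 aldehyde, so the four‑membered carbocycle becomes the six‑membered peroxide.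
3. Forward order: acetoacetate alkylation and sulfonium‑ylide spiroannulation give the cyclobutanone; reduction and hydrozirconation–iodination follow; then ring expansion to the 1,2‑dioxan‑3‑ol, acetate, auxiliary enolate addition and methanolysis; the epoxide fragment is joined last by Suzuki coupling, then saponification.
4. Stereochemistry: both epoxide centres come from Sharpless epoxidation of β‑cyclogeraniol; Cα and C3 come from the valine‑derived thiazolidinethione enolate (2,3‑anti addition); the E alkene comes from syn‑hydrozirconation.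
5. C6 arises from O2 capture by a planar radical and cannot be controlled there. Step 7 turns its two antipodes into diastereomers, and the (6R) series is carried on after chromatography, so at most half of the material is used at that point.
6. The acid‑labile tetrasubstituted epoxide is brought in only after every Lewis‑acid step.

Key step: step 5

Remark: C3–C6, O1, O2 are the 1,2‑dioxane locants (the cyclobutane carbons are named by the dioxane positions they become), Cα is C2 of the propanoic acid, and C1'–C6' are the hexenyl side chain on C6. Compounds 1, 2, 13 and 17 are taken as commercially available.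

**Fragment A (dioxane head)**

Step 1
Reactants: 1 ethyl 3-oxobutanoate; 2 1-bromobut-2-yne
Product: 4 hept-5-yn-2-one, via ethyl 2-acetylhex-4-ynoate 3 (not isolated)
Conditions: NaOEt, EtOH, 0 °C to reflux; then aq. NaOH, 25 °C; then aq. H2SO4, 60 °C (−CO2)
Reagents that add atoms: none
Why: Acetoacetic ester synthesis, in which the stabilised sodium enolate of 1 is C‑alkylated by the propargylic bromide (SN2) and the β‑keto ester is saponified and decarboxylated to the methyl ketone; no stereocentre is formed.

Step 2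
Reactants: 4 hept-5-yn-2-one
Product: 6 2-methyl-2-(pent-3-yn-1-yl)cyclobutan-1-one (racemic), via oxaspiropentane 5 (not isolated)
Conditions: cyclopropyldiphenylsulfonium tetrafluoroborate, KOH (powder), DMSO, 25 °C; then aq. HBF4 (cat.), Et2O, 25 °C
Reagents that add atoms: cyclopropyldiphenylsulfonium tetrafluoroborate, C1CC1[S+](c1ccccc1)c1ccccc1.F[B-](F)(F)F
Why: Sulfonium‑ylide spiroannulation, in which the cyclopropylide adds to the ketone and closes to oxaspiropentane 5, whose acid‑triggered cyclopropylcarbinyl‑to‑cyclobutyl (semipinacol‑type) rearrangement should give the 2,2‑disubstituted cyclobutanone; the new quaternary centre is racemic, which does not matter because it becomes a planar radical in step 5.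

Step 3
Reactants: 6 2-methyl-2-(pent-3-yn-1-yl)cyclobutan-1-one
Product: 7 2-methyl-2-(pent-3-yn-1-yl)cyclobutan-1-ol (racemic, cis/trans mixture)
Conditions: NaBH4, MeOH, 0 °C
Reagents that add atoms: none
Why: Borohydride reduction of the strained ketone; the cis/trans carbinol mixture is used as such because both cyclobutane stereocentres are erased in step 5.

Step 4
Reactants: 7 2-methyl-2-(pent-3-yn-1-yl)cyclobutan-1-ol
Product: 9 2-[(3E)-4-iodopent-3-en-1-yl]-2-methylcyclobutan-1-ol (racemic, cis/trans mixture), via alkenylzirconocene alkoxide 8 (not isolated)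
Conditions: Cp2Zr(H)Cl (3 equiv), THF, 25 to 45 °C; then iodine, 0 °C
Reagents that add atoms: iodine, [I][I]
Why: Hydrozirconation–iodination, in which syn addition of Zr–H across the 2‑alkyne, equilibrated with excess reagent so that zirconium sits on the less hindered methyl‑bearing carbon, and iodinolysis with retention should give the (E)‑2‑iodoalkene that fixes the geometry of the future trisubstituted alkene; the free hydroxyl only consumes one equivalent of hydride.

Step 5
Reactants: 9 2-[(3E)-4-iodopent-3-en-1-yl]-2-methylcyclobutan-1-ol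
Product: 11 6-[(3E)-4-iodopent-3-en-1-yl]-6-methyl-1,2-dioxan-3-ol (racemic at C6, anomeric mixture), via hydroperoxy aldehyde 10 (not isolated)
Conditions: Co(acac)2 (10 mol%), O2 (1 atm), CH2Cl2, 25 °C
Reagents that add atoms: dioxygen, O=O
Why: Co(acac)2 and O2 should give a cobalt peroxo species (cobalt trivalent) that exchanges with the carbinol of 9; the derived alkoxy radical undergoes β‑scission of the C3–C6 bond, driven by release of the cyclobutane ring strain, to the aldehyde and the tertiary C6 radical, which captures O2, and the peroxyl radical is reduced to hydroperoxide 10 with return of divalent cobalt. The closest known reaction type is the cobalt‑catalysed aerobic ring expansion of cyclobutanols to 1,2‑dioxan‑3‑ols (and of cyclopropanols to 1,2‑dioxolan‑3‑ols). The only ring closure is the reversible 6‑exo‑trig addition of the hydroperoxide to the aldehyde carbon (peroxy‑hemiacetalisation), so the four‑membered carbocycle becomes the six‑membered peroxide with C3–C6 all retained. C6 is created by oxygen capture at a planar radical and therefore forms in both configurations (dealt with in step 7), while C3 is an equilibrating hemiacetal carbon under thermodynamic control that is re‑set in step 7. The step needs cleavage of C3–C6 rather than C3–C4, which the quaternary C6 secures (tertiary versus primary radical), and it needs the iodoalkene to stay untouched, which holds because the C6 radical could reach it only by disfavoured 4‑exo or 5‑endo closure.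

Step 6
Reactants: 11 6-[(3E)-4-iodopent-3-en-1-yl]-6-methyl-1,2-dioxan-3-ol
Product: 12 6-[(3E)-4-iodopent-3-en-1-yl]-6-methyl-1,2-dioxan-3-yl acetate (racemic at C6, anomeric mixture)
Conditions: Ac2O, pyridine, DMAP (cat.), CH2Cl2, 0 °C
Reagents that add atoms: acetic anhydride, CC(=O)OC(C)=O
Why: O‑Acylation of the peroxy‑hemiacetal hydroxyl under weak base installs the anomeric leaving group for peroxycarbenium formation; the anomeric mixture is of no consequence.

Step 7
Reactants: 12 6-[(3E)-4-iodopent-3-en-1-yl]-6-methyl-1,2-dioxan-3-yl acetate; 13 (4S)-3-propanoyl-4-(propan-2-yl)-1,3-thiazolidine-2-thione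
Product: 15 (4S)-3-[(2R)-2-[(3R,6R)-6-[(3E)-4-iodopent-3-en-1-yl]-6-methyl-1,2-dioxan-3-yl]propanoyl]-4-(propan-2-yl)-1,3-thiazolidine-2-thione, via titanium enolate 14 (not isolated)
Conditions: 13, TiCl4, iPr2NEt, CH2Cl2, −78 to −40 °C; then 12, TiCl4, −78 °C; silica gel chromatography to remove the C6 epimer
Reagents that add atoms: none
Why: Proposed new method: TiCl4 should ionise the anomeric acetate of 12 to a cyclic peroxycarbenium ion (a species known to be trapped by silyl ketene acetals and allylsilanes), which the chelated Z‑titanium enolate 14 attacks through an open antiperiplanar transition state on the enolate face opposite the isopropyl group, giving the 2,3‑anti adduct with Cα (R) and C3 (R) under auxiliary control for both C6 antipodes of 12, so that the (6R) and (6S) series emerge as separable diastereomers and 15 is taken on; the closest known reaction types are the anti‑selective addition of chiral N‑acylthiazolidinethione titanium enolates to acetal‑derived oxocarbenium ions and the Lewis‑acid Mukaiyama‑type alkylation of 3‑acyloxy‑1,2‑dioxanes.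

Step 8
Reactants: 15 (4S)-3-[(2R)-2-[(3R,6R)-6-[(3E)-4-iodopent-3-en-1-yl]-6-methyl-1,2-dioxan-3-yl]propanoyl]-4-(propan-2-yl)-1,3-thiazolidine-2-thione
Product: 16 methyl (2R)-2-[(3R,6R)-6-[(3E)-4-iodopent-3-en-1-yl]-6-methyl-1,2-dioxan-3-yl]propanoate
Conditions: MeOH, imidazole, CH2Cl2, 25 °C
Reagents that add atoms: methanol, CO
Why: Nucleophilic acyl substitution of the activated N‑acylthiazolidinethione by methanol under imidazole catalysis, mild enough to avoid Cα epimerisation and retro‑peroxy‑Michael ring opening, and it removes the sulfur auxiliary before the palladium step.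

**Fragment B (epoxide)**

Step 9
Reactants: 17 2,6,6-trimethylcyclohex-1-ene-1-carbaldehyde (β-cyclocitral)
Product: 18 (2,6,6-trimethylcyclohex-1-en-1-yl)methanol (β-cyclogeraniol)
Conditions: NaBH4, MeOH, 0 °C
Reagents that add atoms: none
Why: 1,2‑Reduction of the hindered enal with borohydride gives the allylic alcohol needed as the directing group.

Step 10
Reactants: 18 (2,6,6-trimethylcyclohex-1-en-1-yl)methanol
Product: 19 [(1R,6R)-2,2,6-trimethyl-7-oxabicyclo[4.1.0]heptan-1-yl]methanol
Conditions: Ti(OiPr)4 (cat.), D-(−)-diethyl tartrate (cat.), tBuOOH, 4 Å MS, CH2Cl2, −20 °C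
Reagents that add atoms: tert-butyl hydroperoxide, CC(C)(C)OO
Why: Sharpless asymmetric epoxidation, in which the allylic alkoxide binds the Ti(OiPr)4–tartrate catalyst and D‑(−)‑diethyl tartrate should deliver the peroxide oxygen to the alkene face that gives the (1R,6R) epoxy alcohol (the 2R series), setting both epoxide stereocentres in one syn oxygen transfer.

Step 11
Reactants: 19 [(1R,6R)-2,2,6-trimethyl-7-oxabicyclo[4.1.0]heptan-1-yl]methanol
Product: 20 (1S,6R)-2,2,6-trimethyl-7-oxabicyclo[4.1.0]heptane-1-carbaldehyde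
Conditions: (nPr4N)RuO4 (cat.), N-methylmorpholine N-oxide, 4 Å MS, CH2Cl2, 25 °C
Reagents that add atoms: none
Why: Ley–Griffith oxidation under neutral conditions converts the primary alcohol to the non‑enolisable aldehyde without acid that could open the tetrasubstituted epoxide (the descriptor at C1 changes by priority only).

Step 12
Reactants: 20 (1S,6R)-2,2,6-trimethyl-7-oxabicyclo[4.1.0]heptane-1-carbaldehyde
Product: 21 (1S,6R)-1-ethenyl-2,2,6-trimethyl-7-oxabicyclo[4.1.0]heptane
Conditions: Ph3PCH3Br, KOtBu, THF, 0 to 25 °C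
Reagents that add atoms: methyltriphenylphosphonium bromide, C[P+](c1ccccc1)(c1ccccc1)c1ccccc1.[Br-]
Why: Wittig methylenation of the non‑enolisable aldehyde with the unstabilised ylide gives the vinyl epoxide and leaves the stereocentres untouched.

**Union and end game**

Step 13
Reactants: 21 (1S,6R)-1-ethenyl-2,2,6-trimethyl-7-oxabicyclo[4.1.0]heptane; 16 methyl (2R)-2-[(3R,6R)-6-[(3E)-4-iodopent-3-en-1-yl]-6-methyl-1,2-dioxan-3-yl]propanoate
Product: 23 methyl (2R)-2-[(3R,6R)-6-methyl-6-[(3E)-4-methyl-6-[(1S,6R)-2,2,6-trimethyl-7-oxabicyclo[4.1.0]heptan-1-yl]hex-3-en-1-yl]-1,2-dioxan-3-yl]propanoate, via alkylborane 22 (not isolated)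
Conditions: 21, 9-BBN, THF, 0 to 25 °C; then 16, PdCl2(dppf) (cat.), AsPh3, Cs2CO3, DMF/THF/H2O, 25 °C
Reagents that add atoms: none
Why: B‑alkyl Suzuki–Miyaura coupling, in which anti‑Markovnikov hydroboration gives primary alkylborane 22 that, after base activation, transmetalates to the palladium species formed by oxidative addition of the alkenyl iodide to zerovalent palladium, with retention of the E geometry; palladium cross‑couplings are tolerated by unstrained 1,2‑dioxanes, and the epoxide meets only mild base.

Step 14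
Reactants: 23 methyl (2R)-2-[(3R,6R)-6-methyl-6-[(3E)-4-methyl-6-[(1S,6R)-2,2,6-trimethyl-7-oxabicyclo[4.1.0]heptan-1-yl]hex-3-en-1-yl]-1,2-dioxan-3-yl]propanoate
Product: 24 (2R)-2-[(3R,6R)-6-methyl-6-[(3E)-4-methyl-6-[(1S,6R)-2,2,6-trimethyl-7-oxabicyclo[4.1.0]heptan-1-yl]hex-3-en-1-yl]-1,2-dioxan-3-yl]propanoic acid (CNP0252106.4)
Conditions: LiOH, THF/MeOH/H2O, 0 to 25 °C; then cold dilute HCl to pH 4–5
Reagents that add atoms: lithium hydroxide, [Li+].[OH-]
Why: Saponification of the methyl ester, a standard last step for β‑peroxy esters, followed by cold acidification to pH 4–5 so that the epoxide does not open and Cα does not epimerise, should give the target.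

**Compound list**
1 | ethyl 3-oxobutanoate | CCOC(=O)CC(C)=O | starting material
2 | 1-bromobut-2-yne | CC#CCBr | starting material
3 | ethyl 2-acetylhex-4-ynoate (racemic) | CCOC(=O)C(CC#CC)C(C)=O | intermediate
4 | hept-5-yn-2-one | CC#CCCC(C)=O | intermediate
5 | 2-methyl-2-(pent-3-yn-1-yl)-1-oxaspiro[2.2]pentane (racemic) | CC#CCCC1(C)OC12CC2 | intermediate
6 | 2-methyl-2-(pent-3-yn-1-yl)cyclobutan-1-one (racemic) | CC#CCCC1(C)CCC1=O | intermediate
7 | 2-methyl-2-(pent-3-yn-1-yl)cyclobutan-1-ol (racemic, cis/trans mixture) | CC#CCCC1(C)CCC1O | intermediate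
8 | alkenylzirconocene alkoxide: O-[chlorobis(cyclopentadienyl)zirconium] derivative of 2-[(3E)-4-[chlorobis(cyclopentadienyl)zirconio]pent-3-en-1-yl]-2-methylcyclobutan-1-ol | C/C(=C\CCC1(C)CCC1O[Zr](Cl)(C1C=CC=C1)C1C=CC=C1)[Zr](Cl)(C1C=CC=C1)C1C=CC=C1 | intermediate
9 | 2-[(3E)-4-iodopent-3-en-1-yl]-2-methylcyclobutan-1-ol (racemic, cis/trans mixture) | C/C([I])=C\CCC1(C)CCC1O | intermediate
10 | (7E)-4-hydroperoxy-8-iodo-4-methylnon-7-enal (racemic) | C/C([I])=C\CCC(C)(OO)CCC=O | intermediate
11 | 6-[(3E)-4-iodopent-3-en-1-yl]-6-methyl-1,2-dioxan-3-ol (racemic at C6, anomeric mixture) | C/C([I])=C\CCC1(C)CCC(O)OO1 | intermediate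
12 | 6-[(3E)-4-iodopent-3-en-1-yl]-6-methyl-1,2-dioxan-3-yl acetate (racemic at C6, anomeric mixture) | C/C([I])=C\CCC1(C)CCC(OC(C)=O)OO1 | intermediate
13 | (4S)-3-propanoyl-4-(propan-2-yl)-1,3-thiazolidine-2-thione | CCC(=O)N1C(=S)SC[C@@H]1C(C)C | starting material
14 | titanium enolate: (4S)-4-(propan-2-yl)-3-[(1Z)-1-(trichlorotitaniooxy)prop-1-en-1-yl]-1,3-thiazolidine-2-thione | C/C=C(\O[Ti](Cl)(Cl)Cl)N1C(=S)SC[C@@H]1C(C)C | intermediate
15 | (4S)-3-[(2R)-2-[(3R,6R)-6-[(3E)-4-iodopent-3-en-1-yl]-6-methyl-1,2-dioxan-3-yl]propanoyl]-4-(propan-2-yl)-1,3-thiazolidine-2-thione | C/C([I])=C\CC[C@]1(C)CC[C@H]([C@@H](C)C(=O)N2C(=S)SC[C@@H]2C(C)C)OO1 | intermediate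
16 | methyl (2R)-2-[(3R,6R)-6-[(3E)-4-iodopent-3-en-1-yl]-6-methyl-1,2-dioxan-3-yl]propanoate | C/C([I])=C\CC[C@]1(C)CC[C@H]([C@@H](C)C(=O)OC)OO1 | intermediate
17 | 2,6,6-trimethylcyclohex-1-ene-1-carbaldehyde (β-cyclocitral) | CC1=C(C=O)C(C)(C)CCC1 | starting material
18 | (2,6,6-trimethylcyclohex-1-en-1-yl)methanol (β-cyclogeraniol) | CC1=C(CO)C(C)(C)CCC1 | intermediate
19 | [(1R,6R)-2,2,6-trimethyl-7-oxabicyclo[4.1.0]heptan-1-yl]methanol | OC[C@@]12O[C@]1(C)CCCC2(C)C | intermediate
20 | (1S,6R)-2,2,6-trimethyl-7-oxabicyclo[4.1.0]heptane-1-carbaldehyde | O=C[C@@]12O[C@]1(C)CCCC2(C)C | intermediate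
21 | (1S,6R)-1-ethenyl-2,2,6-trimethyl-7-oxabicyclo[4.1.0]heptane | C=C[C@@]12O[C@]1(C)CCCC2(C)C | intermediate
22 | 9-[2-[(1S,6R)-2,2,6-trimethyl-7-oxabicyclo[4.1.0]heptan-1-yl]ethyl]-9-borabicyclo[3.3.1]nonane | C(CB1C2CCCC1CCC2)[C@@]12O[C@]1(C)CCCC2(C)C | intermediate
23 | methyl (2R)-2-[(3R,6R)-6-methyl-6-[(3E)-4-methyl-6-[(1S,6R)-2,2,6-trimethyl-7-oxabicyclo[4.1.0]heptan-1-yl]hex-3-en-1-yl]-1,2-dioxan-3-yl]propanoate | C/C(=C\CC[C@]1(C)CC[C@H]([C@@H](C)C(=O)OC)OO1)CC[C@@]12O[C@]1(C)CCCC2(C)C | intermediate
24 | (2R)-2-[(3R,6R)-6-methyl-6-[(3E)-4-methyl-6-[(1S,6R)-2,2,6-trimethyl-7-oxabicyclo[4.1.0]heptan-1-yl]hex-3-en-1-yl]-1,2-dioxan-3-yl]propanoic acid | C/C(=C\CC[C@]1(C)CC[C@H]([C@@H](C)C(=O)O)OO1)CC[C@@]12O[C@]1(C)CCCC2(C)C | target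

**Step count and risks**
Total step count: 14 (fragment A steps 1–8, fragment B steps 9–12, union and end game steps 13–14). Longest linear sequence: 10 steps (1–8, 13, 14).

Steps most likely to fail:

Step 7 (Proposed new method). The Lewis acid may instead trigger heterolysis of the tertiary C6–O bond and fragmentation of the peroxide, the titanium enolate may be oxidised by the O–O bond, or facial selectivity at the cyclic peroxycarbenium ion may be poor; in any case only the (6R) half of racemic 12 can give 15. Fallback with known chemistry: starting from 11, Wittig olefination of the masked aldehyde with methyl 2-(triphenylphosphoranylidene)propanoate (toluene, 50 °C) should give methyl (2E,9E)-6-hydroperoxy-10-iodo-2,6-dimethylundeca-2,9-dienoate F1. Treatment with Et2NH in CF3CH2OH should close it by intramolecular peroxy‑Michael addition to methyl 2-[6-[(3E)-4-iodopent-3-en-1-yl]-6-methyl-1,2-dioxan-3-yl]propanoate F2 (racemic, mixture of diastereomers). The required diastereomer is isolated on silica gel and resolved by preparative HPLC on a chiral stationary phase, rejoining the route at 16.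

Step 13. The O–O bond may be reduced by the alkylborane or by zerovalent palladium, transmetalation of the hindered borane may be slow so that protodeboronation wins, or the base may open the β‑peroxy ester by retro‑Michael elimination. Fallback that moves the coupling ahead of peroxide formation and avoids any Lewis acid on the epoxide: starting from 9 and 22 (made from 21), the same Suzuki coupling at the cyclobutanol stage should give 2-methyl-2-[(3E)-4-methyl-6-[(1S,6R)-2,2,6-trimethyl-7-oxabicyclo[4.1.0]heptan-1-yl]hex-3-en-1-yl]cyclobutan-1-ol F3. Ring expansion with Co(acac)2 and O2 should give 6-methyl-6-[(3E)-4-methyl-6-[(1S,6R)-2,2,6-trimethyl-7-oxabicyclo[4.1.0]heptan-1-yl]hex-3-en-1-yl]-1,2-dioxan-3-ol F4. Wittig olefination with methyl 2-(triphenylphosphoranylidene)propanoate should give methyl (2E,9E)-6-hydroperoxy-2,6,10-trimethyl-12-[(1S,6R)-2,2,6-trimethyl-7-oxabicyclo[4.1.0]heptan-1-yl]dodeca-2,9-dienoate F5. Base‑mediated peroxy‑Michael cyclisation (Et2NH, CF3CH2OH) and HPLC separation of the diastereomers rejoin the route at 23.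

Step 5. The carbinol may be over‑oxidised to the cyclobutanone, the peroxyl radical may be reduced past the hydroperoxide to the alcohol (giving a lactol), or the cobalt catalyst may be deactivated before conversion is complete. Fallback that builds the tertiary hydroperoxide by an ionic route: starting from 4, addition of [2-(1,3-dioxolan-2-yl)ethyl]magnesium bromide should give 1-(1,3-dioxolan-2-yl)-3-methyloct-6-yn-3-ol F6. Hydrozirconation–iodination as in step 4 should give (6E)-1-(1,3-dioxolan-2-yl)-7-iodo-3-methyloct-6-en-3-ol F7. Aqueous H2O2 with catalytic H2SO4 in Et2O at 0 °C should convert the tertiary alcohol into the hydroperoxide, which closes on the acetal carbon to 2-[[6-[(3E)-4-iodopent-3-en-1-yl]-6-methyl-1,2-dioxan-3-yl]oxy]ethan-1-ol F8. Mild aqueous acid hydrolysis of this peroxyacetal rejoins the route at 11.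

Further compounds
F1 | step 7 | methyl (2E,9E)-6-hydroperoxy-10-iodo-2,6-dimethylundeca-2,9-dienoate (racemic) | COC(=O)/C(C)=C/CCC(C)(OO)CC/C=C(\C)[I]
F2 | step 7 | methyl 2-[6-[(3E)-4-iodopent-3-en-1-yl]-6-methyl-1,2-dioxan-3-yl]propanoate (racemic, mixture of diastereomers) | C/C([I])=C\CCC1(C)CCC(C(C)C(=O)OC)OO1
F3 | step 13 | 2-methyl-2-[(3E)-4-methyl-6-[(1S,6R)-2,2,6-trimethyl-7-oxabicyclo[4.1.0]heptan-1-yl]hex-3-en-1-yl]cyclobutan-1-ol (mixture at the cyclobutane centres) | C/C(=C\CCC1(C)CCC1O)CC[C@@]12O[C@]1(C)CCCC2(C)C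
F4 | step 13 | 6-methyl-6-[(3E)-4-methyl-6-[(1S,6R)-2,2,6-trimethyl-7-oxabicyclo[4.1.0]heptan-1-yl]hex-3-en-1-yl]-1,2-dioxan-3-ol (mixture at C3 and C6) | C/C(=C\CCC1(C)CCC(O)OO1)CC[C@@]12O[C@]1(C)CCCC2(C)C
F5 | step 13 | methyl (2E,9E)-6-hydroperoxy-2,6,10-trimethyl-12-[(1S,6R)-2,2,6-trimethyl-7-oxabicyclo[4.1.0]heptan-1-yl]dodeca-2,9-dienoate (mixture at C6) | COC(=O)/C(C)=C/CCC(C)(OO)CC/C=C(\C)CC[C@@]12O[C@]1(C)CCCC2(C)C
F6 | step 5 | 1-(1,3-dioxolan-2-yl)-3-methyloct-6-yn-3-ol (racemic) | CC#CCCC(C)(O)CCC1OCCO1
F7 | step 5 | (6E)-1-(1,3-dioxolan-2-yl)-7-iodo-3-methyloct-6-en-3-ol (racemic) | C/C([I])=C\CCC(C)(O)CCC1OCCO1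
F8 | step 5 | 2-[[6-[(3E)-4-iodopent-3-en-1-yl]-6-methyl-1,2-dioxan-3-yl]oxy]ethan-1-ol (racemic at C6, anomeric mixture) | C/C([I])=C\CCC1(C)CCC(OCCO)OO1
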